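**Retrosynthetic overview**

- The strategy rests on one feature: the arene (C1 side chain, C2/C4/C6 OH, C5 isobutyryl) is a folded tetraketide, and ring carbon C6 is linked through C1, C1' and C2' to the tertiary carbinol C3'. The atoms C6(=O)–C1–C1'–C2'–C3'–O therefore form a δ-lactone, which serves both as the ester of a Claisen aromatisation and as the protecting group of the tertiary alcohol.
- Key disconnection: arene bond C5–C6, leading back to the (6S)-3-(6-methyl-3,5-dioxoheptanoyl) δ-lactone. The carbocycle is the last ring formed, and the lactone ring opens in the same step.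
- The triketo chain is grown from a 3-acetyl δ-lactone by two polyanion acylations with Weinreb amides (acetyl, then isobutyryl).
- The 3-acetyl δ-lactone (first ring formed) comes from acetoacetic ester alkylation with a hydroxy iodide followed by acylketene lactonisation.
- The iodide comes from (S)-linalool by vinyl-selective hydroboration and primary iodination; linalool supplies the only stereocentre.

Key step: step 7

Remark: (S)-(+)-linalool is assumed to be bought in high enantiomeric purity, since no step makes or breaks a bond at its carbinol carbon; β-dicarbonyl compounds 6, 8, 11 and 14 are drawn as keto forms and are epimeric or enolised at the carbon between the carbonyls.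

**Step 1**
Reactants: 1 (S)-linalool
Product: 3 (3S)-3,7-dimethyloct-6-ene-1,3-diol, via B-alkyl-9-BBN adduct 2 (not isolated)
Conditions: 9-BBN (2 equiv), THF, 0 °C to rt; then 3 M NaOH, 30% H2O2, 0 °C to rt
Reagents that add atoms: hydrogen peroxide, OO (oxygen of the new OH); 9-borabicyclo[3.3.1]nonane, [H]B1C2CCCC1CCC2 (its boron and carbons remain only in intermediate 2)
Why: Anti-Markovnikov hydroboration–oxidation, in which 9-BBN reacts with the monosubstituted vinyl group far faster than with the trisubstituted alkene and places boron on the terminal carbon; the carbinol stereocentre is untouched.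

**Step 2**
Reactants: 3 (3S)-3,7-dimethyloct-6-ene-1,3-diol
Product: 4 (3S)-1-iodo-3,7-dimethyloct-6-en-3-ol
Conditions: PPh3, imidazole, I2 (premixed so that no free iodine meets the alkene), CH2Cl2, 0 °C; then 3
Reagents that add atoms: iodine, II
Why: Appel-type iodination, in which only the unhindered primary hydroxyl forms the alkoxyphosphonium ion that iodide displaces by SN2, so the tertiary alcohol stays free.

**Step 3**
Reactants: 4 (3S)-1-iodo-3,7-dimethyloct-6-en-3-ol; 5 tert-butyl acetoacetate
Product: 6 tert-butyl (5S)-2-acetyl-5-hydroxy-5,9-dimethyldec-8-enoate (both C2 epimers)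
Conditions: 5 (1.5 equiv), NaH (1.4 equiv), THF, 0 °C; then 4, DMF, 50 °C
Reagents that add atoms: none
Why: Acetoacetic ester C-alkylation, in which the soft sodium enolate (kept in excess over NaH so that no alkoxide can close an oxetane) displaces the primary iodide by SN2; the new C2 centre forms as both epimers, which does not matter because it later becomes sp2.

**Step 4**
Reactants: 6 tert-butyl (5S)-2-acetyl-5-hydroxy-5,9-dimethyldec-8-enoate
Product: 8 (6S)-3-acetyl-6-methyl-6-(4-methylpent-3-en-1-yl)oxan-2-one (C3 epimers and enol), via acylketene 7 (not isolated)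
Conditions: toluene (0.02 M), 110 °C, slow N2 sweep to remove t-BuOH, acid-free glassware
Reagents that add atoms: none
Why: Acylketene lactonisation (thermal transesterification of a tert-butyl β-keto ester): the enol form loses tert-butanol by retro-ene elimination to give ketene 7, which the tertiary hydroxyl traps to close the six-membered lactone under neutral conditions that spare the alkene and the C–O stereocentre.

**Step 5**
Reactants: 8 (6S)-3-acetyl-6-methyl-6-(4-methylpent-3-en-1-yl)oxan-2-one; 9 N-methoxy-N-methylacetamide
Product: 11 (6S)-6-methyl-6-(4-methylpent-3-en-1-yl)-3-(3-oxobutanoyl)oxan-2-one, via lithium hemiaminal adduct 10 (not isolated)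
Conditions: LDA (2.3 equiv), THF, −78 to 0 °C; then 9, −78 to 0 °C; AcOH, −78 °C
Reagents that add atoms: none
Why: γ-Acylation of a β-keto ester dianion (known for α-acetyl lactones): the second deprotonation occurs at the acetyl CH3, this carbon attacks the Weinreb amide, and the chelated adduct 10 persists until the quench, so the more acidic product cannot consume dianion while the enolised lactone carbonyl is shielded from attack.

**Step 6**
Reactants: 11 (6S)-6-methyl-6-(4-methylpent-3-en-1-yl)-3-(3-oxobutanoyl)oxan-2-one; 12 N-methoxy-N,2-dimethylpropanamide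
Product: 14 (6S)-6-methyl-3-(6-methyl-3,5-dioxoheptanoyl)-6-(4-methylpent-3-en-1-yl)oxan-2-one (both C3 epimers), via lithium hemiaminal adduct 13 (not isolated)
Conditions: LDA (3.3 equiv), THF, −78 to 0 °C; then 12, −78 to 0 °C; AcOH/THF, −78 °C; cold pH 5 buffer work-up; crude 14 kept cold and used at once
Reagents that add atoms: none
Why: Terminal acylation of a 3,5-dioxo ester trianion: three equivalents of LDA deprotonate the lactone α-carbon, the inter-ketone CH2 and the terminal CH3, the last and most basic site attacks the Weinreb amide, and adduct 13 releases the fourth carbonyl only on the cold buffered quench, which should keep 14 from cyclising in the flask.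

**Step 7**
Reactants: 14 (6S)-6-methyl-3-(6-methyl-3,5-dioxoheptanoyl)-6-(4-methylpent-3-en-1-yl)oxan-2-one
Product: 16 1-{2,4,6-trihydroxy-3-[(3S)-3-hydroxy-3,7-dimethyloct-6-en-1-yl]phenyl}-2-methylpropan-1-one, via cyclohexane-1,3,5-trione 15 (not isolated)
Conditions: MgCl2 (2.5 equiv), Et3N (3 equiv), MeCN (0.02 M), Ar, 0 °C to rt (40 °C if slow); then cold 0.5 M HCl to pH 4
Reagents that add atoms: none
Why: Proposed new method: Mg(II)/Et3N soft enolisation should turn the 1,3,5-triketone into a magnesium bis-enolate in which chain carbon C4 (the CH2 between the 3-oxo group and the 5-oxo, i.e. isobutyryl, carbonyl) is nucleophilic while the lactone α-carbon, the least acidic of the three sites, stays protonated; C4 adds to the Mg-bound lactone carbonyl (new arene bond C5–C6), the tetrahedral intermediate expels the tertiary C3' oxygen with general-acid help from Et3NH+, so the lactone opens as the carbocycle closes, and trione 15 enolises irreversibly to the phloroglucinol. The closest known reaction type is the magnesium-mediated Claisen (Dieckmann-type) cyclisation of 3,5,7-trioxo esters and of 6-(2-oxoalkyl)-4-hydroxy-2-pyrones to acylphloroglucinols, together with Mg(II)/amine C-acylation of 1,3-dicarbonyls; new here is a δ-lactone as the internal ester, whose E-ester geometry makes it a better acyl acceptor than an open-chain ester and should offset the poorer tertiary alkoxide leaving group. The one ring closes in a 6-(enolexo)-exo-trig mode through a six-membered Mg-chelated enolate–carbonyl transition state. No stereocentre is created: only the acyl C–O bond of the lactone breaks, so C3' keeps its S configuration, and both C3 epimers of 14 converge because that carbon becomes aromatic. The step needs C-acylation to win over O-acylation to a 4-hydroxy-2-pyrone and over aldol closure of the lactone α-carbon onto the isobutyryl carbonyl; Mg chelation favours C-acylation and keeps the pyrone pathway reversible (the freed alkoxide stays tethered), and the aldol is disfavoured because the isobutyryl carbonyl is enolised and hindered, the α-carbon would become a quaternary spiro centre and that product cannot aromatise.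

**Compound list**

1 | (S)-linalool, (3S)-3,7-dimethylocta-1,6-dien-3-ol | CC(C)=CCC[C@](C)(O)C=C | starting material
2 | B-[(3R)-3-hydroxy-3,7-dimethyloct-6-en-1-yl]-9-borabicyclo[3.3.1]nonane (not isolated; R only by CIP rank of the boryl chain, same spatial arrangement) | CC(C)=CCC[C@](C)(O)CCB1C2CCCC1CCC2 | intermediate
3 | (3S)-3,7-dimethyloct-6-ene-1,3-diol | CC(C)=CCC[C@](C)(O)CCO | intermediate
4 | (3S)-1-iodo-3,7-dimethyloct-6-en-3-ol | CC(C)=CCC[C@](C)(O)CCI | intermediate
5 | tert-butyl acetoacetate | CC(=O)CC(=O)OC(C)(C)C | starting material
6 | tert-butyl (5S)-2-acetyl-5-hydroxy-5,9-dimethyldec-8-enoate | CC(C)=CCC[C@](C)(O)CCC(C(C)=O)C(=O)OC(C)(C)C | intermediate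
7 | (5S)-2-acetyl-5-hydroxy-5,9-dimethyldeca-1,8-dien-1-one, acylketene (not isolated) | CC(C)=CCC[C@](C)(O)CCC(C(C)=O)=C=O | intermediate
8 | (6S)-3-acetyl-6-methyl-6-(4-methylpent-3-en-1-yl)oxan-2-one | CC(C)=CCC[C@]1(C)OC(=O)C(C(C)=O)CC1 | intermediate
9 | N-methoxy-N-methylacetamide | CON(C)C(C)=O | starting material
10 | hemiaminal adduct of the dianion of 8 with 9 (not isolated; drawn neutral, present as lithium chelate) | CC(C)=CCC[C@]1(C)OC(=O)C(C(=O)CC(C)(O)N(C)OC)CC1 | intermediate
11 | (6S)-6-methyl-6-(4-methylpent-3-en-1-yl)-3-(3-oxobutanoyl)oxan-2-one | CC(C)=CCC[C@]1(C)OC(=O)C(C(=O)CC(C)=O)CC1 | intermediate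
12 | N-methoxy-N,2-dimethylpropanamide | CON(C)C(=O)C(C)C | starting material
13 | hemiaminal adduct of the trianion of 11 with 12 (not isolated; drawn neutral, present as lithium chelate) | CC(C)=CCC[C@]1(C)OC(=O)C(C(=O)CC(=O)CC(O)(C(C)C)N(C)OC)CC1 | intermediate
14 | (6S)-6-methyl-3-(6-methyl-3,5-dioxoheptanoyl)-6-(4-methylpent-3-en-1-yl)oxan-2-one | CC(C)=CCC[C@]1(C)OC(=O)C(C(=O)CC(=O)CC(=O)C(C)C)CC1 | intermediate
15 | 2-[(3S)-3-hydroxy-3,7-dimethyloct-6-en-1-yl]-4-(2-methylpropanoyl)cyclohexane-1,3,5-trione (not isolated) | CC(C)=CCC[C@](C)(O)CCC1C(=O)CC(=O)C(C(=O)C(C)C)C1=O | intermediate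
16 | 1-{2,4,6-trihydroxy-3-[(3S)-3-hydroxy-3,7-dimethyloct-6-en-1-yl]phenyl}-2-methylpropan-1-one | CC(C)=CCC[C@](C)(O)CCc1c(O)cc(O)c(C(=O)C(C)C)c1O | target

Total step count: 7
Longest linear sequence: 7 steps, from (S)-linalool 1

**Steps most likely to fail**

Step 7 (Proposed new method). The magnesium enolate may acylate on oxygen, or the lactone may open thermally and re-close on oxygen, draining material into a 2-pyrone. The diketonate may also be too weak a nucleophile for the lactone, so that aldol closure and dehydration at the isobutyryl carbonyl take over. The fallback uses known chemistry and sets out from 14. Heating 14 in toluene at 100 °C should drive the O-closure to completion and give the pyrone 4-hydroxy-3-[(3S)-3-hydroxy-3,7-dimethyloct-6-en-1-yl]-6-(3-methyl-2-oxobutyl)-2H-pyran-2-one F1. Treatment with Mg(OMe)2 in MeOH at reflux should then open the pyrone to the open-chain ester methyl 2-[(3S)-3-hydroxy-3,7-dimethyloct-6-en-1-yl]-8-methyl-3,5,7-trioxononanoate F2, which is formed only in the flask. F2 should undergo the established magnesium methoxide Claisen cyclisation with loss of methanol and rejoin the route at target 16.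

Step 6. Acyl transfer from the α-branched Weinreb amide to the trianion may be slow, proton exchange may quench the terminal carbanion, and the tetracarbonyl product may cyclise without control during work-up. The fallback sets out from 11. The same trianion is added to isobutyraldehyde in a fast aldol addition at the terminal carbon, which should give (6S)-3-(5-hydroxy-6-methyl-3-oxoheptanoyl)-6-methyl-6-(4-methylpent-3-en-1-yl)oxan-2-one F3. Oxidation of the secondary alcohol with Dess–Martin periodinane (NaHCO3, CH2Cl2, 0 °C) should then rejoin the route at 14.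

Step 4. Ketene formation from the α-branched ester may be slow enough that cyclodehydration of the δ-hydroxy ketone to a dihydropyran, or loss of isobutene with decarboxylation, competes. The fallback sets out from iodide 4 and builds the lactone before the acetyl group:
- Alkylation of dimethyl malonate (NaH, THF/DMF) should give dimethyl 2-[(3S)-3-hydroxy-3,7-dimethyloct-6-en-1-yl]propanedioate F4.
- Base-catalysed transesterification (cat. NaOMe, toluene, 80 °C, MeOH distilled off) should close the lactone to methyl (6S)-6-methyl-6-(4-methylpent-3-en-1-yl)-2-oxooxane-3-carboxylate F5.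
- Krapcho demethoxycarbonylation (LiCl, H2O, DMSO, 140 °C) should give (6R)-6-methyl-6-(4-methylpent-3-en-1-yl)oxan-2-one F6. The descriptor changes by CIP rank only; the spatial arrangement is the same.
- Crossed Claisen C-acetylation of its lithium enolate (LDA 2.2 equiv, THF, −78 °C) with Weinreb amide 9 should rejoin the route at 8.

**Further compounds**

F1 | step 7 | 4-hydroxy-3-[(3S)-3-hydroxy-3,7-dimethyloct-6-en-1-yl]-6-(3-methyl-2-oxobutyl)-2H-pyran-2-one | CC(C)=CCC[C@](C)(O)CCC1=C(O)C=C(CC(=O)C(C)C)OC1=O
F2 | step 7 | methyl 2-[(3S)-3-hydroxy-3,7-dimethyloct-6-en-1-yl]-8-methyl-3,5,7-trioxononanoate | CC(C)=CCC[C@](C)(O)CCC(C(=O)OC)C(=O)CC(=O)CC(=O)C(C)C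
F3 | step 6 | (6S)-3-(5-hydroxy-6-methyl-3-oxoheptanoyl)-6-methyl-6-(4-methylpent-3-en-1-yl)oxan-2-one | CC(C)=CCC[C@]1(C)OC(=O)C(C(=O)CC(=O)CC(O)C(C)C)CC1
F4 | step 4 | dimethyl 2-[(3S)-3-hydroxy-3,7-dimethyloct-6-en-1-yl]propanedioate | CC(C)=CCC[C@](C)(O)CCC(C(=O)OC)C(=O)OC
F5 | step 4 | methyl (6S)-6-methyl-6-(4-methylpent-3-en-1-yl)-2-oxooxane-3-carboxylate | CC(C)=CCC[C@]1(C)OC(=O)C(C(=O)OC)CC1
F6 | step 4 | (6R)-6-methyl-6-(4-methylpent-3-en-1-yl)oxan-2-one | CC(C)=CCC[C@]1(C)OC(=O)CCC1
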